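## The problem

The target is robinetinidol-(4α→6)-(−)-epigallocatechin. Two flavan-3-ols are joined by one bond from C4 of the upper unit (rings A, B, C; 2R,3S,4S, all-trans) to C6 of the lower unit (rings D, E, F; 2R,3R, 2,3-cis). The lower unit is (−)-epigallocatechin itself, so the difficulty lies in ring C and in the interflavan bond. That bond must reach C6 of ring D, the carbon between O5 and O7, and not C8, which is the more reactive and less crowded position of a 5,7-dioxygenated flavan. C4 of the upper unit is a methine with three large groups (C3, C4a of ring A, C6 of ring D), and ring D must end trans to the 3-OH and cis to the C2 aryl. Ring A is a resorcinol ring without O5, so a C4 cation is less stabilised than in the procyanidin series, and cationic couplings of such units typically give 4α/4β mixtures.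

The feature that opens another way is that C3 (H, OH) and C4 (H, ring A, ring D) are adjacent. The upper unit is therefore the syn, anti-Markovnikov hydrate of the C3=C4 bond of a 4-aryl-2H-chromene, whose only stereocentre, C2 with its ring-B aryl, sits next to C3. In addition, C6 of ring D, flanked by two ether oxygens, becomes an ordinary 2,6-dialkoxyaryl metal once it carries a halogen. The nine phenols (two pyrogallol rings) are sensitive to air and base, and C2 of a free flavan-3-ol epimerises in base, so all phenols stay benzylated until the last step.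

## Retrosynthesis

**15 to 14.** The nine O–H bonds of the phenols are traced back to benzyl ethers and C8–H of ring D to C8–Br. One hydrogenolysis should remove all ten groups from 14. The benzyl ethers make every earlier intermediate stable to air and base, and the bromine is the group that steers functionalisation to C6.

**14 to 12 (key disconnection).** The C3–O bond and the C4–H bond of ring C are cut together, a retro-hydroboration. The alternative cut at C4–C6 would require a hindered arene to attack a secondary cation and would leave the C4 configuration to the cation. Cutting C4–H instead means the crowded centre becomes sp3 by receiving a hydrogen atom. Alkene 12 has one stereocentre in the upper unit instead of three. The forward reaction must place boron at C3, add H and B syn, and use the face opposite to the C2 aryl.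

**12 to 5 and 9 (through 10 and 11).** The C4–C6 bond is now a bond between two sp2 carbons and is cut as a Negishi coupling of alkenyl triflate 5 with arylzinc 11, made from iodide 9 through Grignard 10. No stereocentre is formed, and the 6-regiochemistry is fixed by the position of the iodine. The forward step must distinguish C–I from C–Br and tolerate two ortho benzyloxy groups.

**9 to 8 to 7 to 6.** The C6–I bond, the C8–Br bond and five O–benzyl bonds are removed in turn. Bromination of 7 should go to C8, the intrinsically preferred site. Iodination of 8 then has only C6 left on ring D. Compound 6 is commercial (−)-epigallocatechin, which brings both stereocentres of the lower unit.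

**5 to 4 to 2 and 3; 2 to 1.** The enol triflate 5 comes from flavanone 4 without passing through an enolate. The C2–aryl bond of 4 is cut as an asymmetric conjugate addition of boronic acid 3 to chromone 2, which is the benzyl ether of commercial 7-hydroxychromone 1. This sets C2, the single stereocentre from which C3 and C4 are later derived.

## Roads not taken

**Alternative 1:** The obvious cut is C4–C6 as a Friedel–Crafts bond. A C4-oxygenated, benzylated robinetinidol such as the flavan-3,4-diol A1 would be ionised with a Lewis acid and captured by the C8-blocked nucleophile 8 to give 14 directly. The chosen plan is preferred for three reasons.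
- C6 of 8 lies between two benzyloxy groups and would have to attack a secondary cation to form a carbon with three large substituents. C8-halogenated benzylated flavan-3-ols are known as poor nucleophiles for this reason.
- The resorcinol ring A gives a less stabilised, less selective cation, so a 4α/4β mixture is expected.
- A1 itself needs a flavan-3-ol or dihydroflavonol synthesis plus C4 oxygenation, which is no shorter than steps 1 to 3.

**Alternative 2:** A stereoconvergent ring closure. Here the O1–C2 and C4–C6 bonds are cut. Grignard 10 would add to the carbonyl of the achiral 2'-hydroxychalcone A2 to give the tertiary carbinol A3 as a mixture of epimers. A chiral Brønsted acid would then ionise both epimers to one allyl cation and close ring C to 12 with control of C2. This is shorter and uses an achiral upper precursor. It is not chosen for three reasons.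
- The cation from A3 is stabilised by rings A, B and the trialkoxy ring D, so the ring closure is reversible under the acid that catalyses it and C2 of 12 can equilibrate.
- The induction must come from a counter-anion next to a very large aryl group.
- A di-ortho-substituted aryl nucleophile may add 1,4 to the enone.
The chosen plan sets C2 in the small ketone 4 and never exposes 12 to acid.

**Alternative 3:** Regiocontrol by symmetry. In a 4→6 dimer, C4 of the upper unit is para to the pyran oxygen of ring F, so ring D could start as phloroglucinol. Capture of the cation from A1 by phloroglucinol would give the adduct A4 with no regiochemical question. Ring F would then be built on A4 by C-cinnamylation, asymmetric dihydroxylation, cyclisation through the para hydroxyl, and an oxidation–reduction at C3 to reach the 2,3-cis series. This costs six or more steps on an advanced polyphenol, needs the para oxygen to be distinguished from the two ortho hydroxyls, still depends on the cationic C4 chemistry of Alternative 1, and discards the commercial lower unit 6.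

Key step: step 8

Assumption: 1, 3 and 6 are taken as purchasable, and the ligand antipode in step 2 is chosen by analogy with the known facial preference of this catalyst class; it is exchanged if the 2R ketone forms.

## Route

Step 1
Reactants: 1 7-hydroxy-4H-chromen-4-one
Product: 2 7-(benzyloxy)-4H-chromen-4-one
Conditions: BnBr, K2CO3, DMF, rt
Reagents that add atoms: benzyl bromide, BrCc1ccccc1
Why: Williamson ether synthesis on an acidic, vinylogous carboxylic phenol; no other nucleophilic site is present.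

Step 2
Reactants: 2 7-(benzyloxy)-4H-chromen-4-one; 3 [3,4,5-tris(benzyloxy)phenyl]boronic acid
Product: 4 (2S)-7-(benzyloxy)-2-[3,4,5-tris(benzyloxy)phenyl]-2,3-dihydro-4H-chromen-4-one
Conditions: Pd(OCOCF3)2 (5 mol %), (R)-4-tert-butyl-2-(pyridin-2-yl)-4,5-dihydrooxazole (6 mol %), NH4PF6 (30 mol %), H2O (5 equiv), ClCH2CH2Cl, 60 °C
Reagents that add atoms: none
Why: Palladium-catalysed asymmetric conjugate addition of an arylboronic acid to a chromone, a known route to 2-arylchroman-4-ones; the chiral pyridine–oxazoline aryl-palladium species selects the face of C2=C3 and so sets C2, and the weakly acidic medium should not racemise the product by retro-oxa-Michael opening.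

Step 3
Reactants: 4 (2S)-7-(benzyloxy)-2-[3,4,5-tris(benzyloxy)phenyl]-2,3-dihydro-4H-chromen-4-one
Product: 5 (2S)-7-(benzyloxy)-2-[3,4,5-tris(benzyloxy)phenyl]-2H-chromen-4-yl trifluoromethanesulfonate
Conditions: Tf2O, 2,6-di-tert-butyl-4-methylpyridine, CH2Cl2, 0 °C to rt
Reagents that add atoms: trifluoromethanesulfonic anhydride, O=S(=O)(OS(=O)(=O)C(F)(F)F)C(F)(F)F
Why: Enol triflate formation by O-sulfonylation of the electron-rich aryl ketone and loss of H3 to a hindered pyridine; no enolate is formed, so the base-induced ring opening that racemises flavanones is avoided and C2 is untouched.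

Step 4
Reactants: 6 (−)-epigallocatechin [(2R,3R)-2-(3,4,5-trihydroxyphenyl)chromane-3,5,7-triol]
Product: 7 (2R,3R)-5,7-bis(benzyloxy)-2-[3,4,5-tris(benzyloxy)phenyl]chroman-3-ol
Conditions: BnBr (5.5 equiv), K2CO3, DMF, 0 °C to rt, N2
Reagents that add atoms: benzyl bromide, BrCc1ccccc1
Why: Williamson etherification of the five phenols; carbonate does not deprotonate the secondary 3-OH, and the mild base at low temperature should avoid C2 epimerisation.

Step 5
Reactants: 7 (2R,3R)-5,7-bis(benzyloxy)-2-[3,4,5-tris(benzyloxy)phenyl]chroman-3-ol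
Product: 8 (2R,3R)-5,7-bis(benzyloxy)-8-bromo-2-[3,4,5-tris(benzyloxy)phenyl]chroman-3-ol
Conditions: NBS (1.0 equiv), CH2Cl2, −40 to 0 °C
Reagents that add atoms: N-bromosuccinimide, O=C1CCC(=O)N1Br
Why: Electrophilic aromatic bromination; C8, between O1 and the 7-benzyloxy group, is the most reactive position of ring D in 5,7-di-O-benzyl flavan-3-ols, so one equivalent should give the 8-bromide, which blocks C8 until step 9.

Step 6
Reactants: 8 (2R,3R)-5,7-bis(benzyloxy)-8-bromo-2-[3,4,5-tris(benzyloxy)phenyl]chroman-3-ol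
Product: 9 (2R,3R)-5,7-bis(benzyloxy)-8-bromo-6-iodo-2-[3,4,5-tris(benzyloxy)phenyl]chroman-3-ol
Conditions: NIS (1.1 equiv), CF3CO2H (cat.), CH2Cl2–MeCN, 0 °C to rt, dark
Reagents that add atoms: N-iodosuccinimide, O=C1CCC(=O)N1I
Why: Acid-catalysed electrophilic aromatic iodination at the only remaining ring-D position, C6, which three oxygens activate; ring E and the benzyl arenes are far less activated, and 6,8-dihalogenation of this ring type is known.

Step 7
Reactants: 9 (2R,3R)-5,7-bis(benzyloxy)-8-bromo-6-iodo-2-[3,4,5-tris(benzyloxy)phenyl]chroman-3-ol; 5 (2S)-7-(benzyloxy)-2-[3,4,5-tris(benzyloxy)phenyl]-2H-chromen-4-yl trifluoromethanesulfonate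
Product: 12 (2R,3R)-5,7-bis(benzyloxy)-6-{(2S)-7-(benzyloxy)-2-[3,4,5-tris(benzyloxy)phenyl]-2H-chromen-4-yl}-8-bromo-2-[3,4,5-tris(benzyloxy)phenyl]chroman-3-ol, via ring-D arylmagnesium chloride 10 (not isolated), via ring-D arylzinc chloride 11 (not isolated)
Conditions: MeMgCl (1.0 equiv), THF, −20 °C; i-PrMgCl·LiCl (1.1 equiv), −20 to 0 °C; ZnCl2 (1.2 equiv); then 5, Pd(OAc)2 (3 mol %), SPhos (6 mol %), THF, 40 °C, dark
Reagents that add atoms: none
Why: The 3-OH is first deprotonated, then iodine–magnesium exchange (C–I reacts, the C8–Br bond does not), transmetalation to zinc and Negishi coupling with the alkenyl triflate follow; 2,6-dialkoxyarylzinc reagents are standard partners with biarylphosphine palladium catalysts, and because the crowded bond joins two sp2 carbons no stereocentre is formed or disturbed.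

Step 8
Reactants: 12 (2R,3R)-5,7-bis(benzyloxy)-6-{(2S)-7-(benzyloxy)-2-[3,4,5-tris(benzyloxy)phenyl]-2H-chromen-4-yl}-8-bromo-2-[3,4,5-tris(benzyloxy)phenyl]chroman-3-ol
Product: 14 (2R,3R)-5,7-bis(benzyloxy)-6-{(2R,3S,4S)-7-(benzyloxy)-3-hydroxy-2-[3,4,5-tris(benzyloxy)phenyl]chroman-4-yl}-8-bromo-2-[3,4,5-tris(benzyloxy)phenyl]chroman-3-ol, via C3 alkylborane 13 (not isolated)
Conditions: BH3·THF (5 equiv), THF, 0 °C to rt, dark; then H2O2, aq NaOH–phosphate buffer (pH 8), 0 °C
Reagents that add atoms: hydrogen peroxide, OO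
Why: Hydroboration–oxidation of a trisubstituted 1,1-diarylalkene: H–B adds through a four-centre syn transition state with boron at C3, the less substituted and non-benzylic carbon, and hydrogen at C4, which carries ring A and ring D. The closest known reactions are the hydroboration–oxidation of 2-aryl-2H-chromenes to 2,3-trans-flavan-3-ols and of 4-aryl-2H-chromenes to trans-4-arylchroman-3-ols. No ring is closed. At C3, boron enters on the face of C3=C4 opposite to the ring-B aryl on the adjacent stereocentre C2, and the oxidation proceeds with retention, so the 3-OH is trans to the C2 aryl (3S). At C4, the hydrogen arrives in the same syn event on the same face, so H4 is cis to O3 and ring D ends trans to the 3-OH and cis to the C2 aryl (4S, the 4α bond). The two benzyloxy groups beside C6 lie one above and one below the alkene plane because ring D is twisted out of conjugation, so they should slow the addition but not bias the face, and the crowded carbon receives only a hydrogen atom. Regioselectivity is secured by the 1,1-diaryl substitution at C4 and facial selectivity by C2; the aryl bromide and benzyl ethers are inert to borane, the lower 3-OH only consumes one B–H, and a buffered oxidation limits β-elimination of boron with O1.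

Step 9
Reactants: 14 (2R,3R)-5,7-bis(benzyloxy)-6-{(2R,3S,4S)-7-(benzyloxy)-3-hydroxy-2-[3,4,5-tris(benzyloxy)phenyl]chroman-4-yl}-8-bromo-2-[3,4,5-tris(benzyloxy)phenyl]chroman-3-ol
Product: 15 robinetinidol-(4α→6)-(−)-epigallocatechin [(2R,3R)-6-[(2R,3S,4S)-3,7-dihydroxy-2-(3,4,5-trihydroxyphenyl)chroman-4-yl]-2-(3,4,5-trihydroxyphenyl)chromane-3,5,7-triol]
Conditions: H2 (1 atm), Pd(OH)2/C, Et3N, THF–MeOH–H2O, rt; filtration and lyophilisation under argon
Reagents that add atoms: none
Why: Hydrogenolysis of nine benzyl ethers together with hydrodebromination of the aryl bromide, with Et3N taking up HBr; the ring C–O bonds at C2 and the C4 methines of flavan-3-ols are known to survive these conditions, and no stereocentre is involved.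

## Compound list

1 | 7-hydroxy-4H-chromen-4-one | O=c1ccoc2cc(O)ccc12 | starting material
2 | 7-(benzyloxy)-4H-chromen-4-one | O=c1ccoc2cc(OCc3ccccc3)ccc12 | intermediate
3 | [3,4,5-tris(benzyloxy)phenyl]boronic acid | OB(O)c1cc(OCc2ccccc2)c(OCc2ccccc2)c(OCc2ccccc2)c1 | starting material
4 | (2S)-7-(benzyloxy)-2-[3,4,5-tris(benzyloxy)phenyl]-2,3-dihydro-4H-chromen-4-one | O=C1C[C@@H](c2cc(OCc3ccccc3)c(OCc3ccccc3)c(OCc3ccccc3)c2)Oc2cc(OCc3ccccc3)ccc12 | intermediate
5 | (2S)-7-(benzyloxy)-2-[3,4,5-tris(benzyloxy)phenyl]-2H-chromen-4-yl trifluoromethanesulfonate | O=S(=O)(OC1=C[C@@H](c2cc(OCc3ccccc3)c(OCc3ccccc3)c(OCc3ccccc3)c2)Oc2cc(OCc3ccccc3)ccc12)C(F)(F)F | intermediate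
6 | (−)-epigallocatechin, (2R,3R)-2-(3,4,5-trihydroxyphenyl)chromane-3,5,7-triol | Oc1cc(O)c2c(c1)O[C@H](c1cc(O)c(O)c(O)c1)[C@H](O)C2 | starting material
7 | (2R,3R)-5,7-bis(benzyloxy)-2-[3,4,5-tris(benzyloxy)phenyl]chroman-3-ol | C(c1ccccc1)Oc1cc(OCc2ccccc2)c2c(c1)O[C@H](c1cc(OCc3ccccc3)c(OCc3ccccc3)c(OCc3ccccc3)c1)[C@H](O)C2 | intermediate
8 | (2R,3R)-5,7-bis(benzyloxy)-8-bromo-2-[3,4,5-tris(benzyloxy)phenyl]chroman-3-ol | C(c1ccccc1)Oc1cc(OCc2ccccc2)c2c(c1Br)O[C@H](c1cc(OCc3ccccc3)c(OCc3ccccc3)c(OCc3ccccc3)c1)[C@H](O)C2 | intermediate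
9 | (2R,3R)-5,7-bis(benzyloxy)-8-bromo-6-iodo-2-[3,4,5-tris(benzyloxy)phenyl]chroman-3-ol | C(c1ccccc1)Oc1c(I)c(OCc2ccccc2)c2c(c1Br)O[C@H](c1cc(OCc3ccccc3)c(OCc3ccccc3)c(OCc3ccccc3)c1)[C@H](O)C2 | intermediate
10 | ring-D C6 arylmagnesium chloride of 9, 3-OH as chloromagnesium alkoxide | C(c1ccccc1)Oc1c([Mg]Cl)c(OCc2ccccc2)c2c(c1Br)O[C@H](c1cc(OCc3ccccc3)c(OCc3ccccc3)c(OCc3ccccc3)c1)[C@H](O[Mg]Cl)C2 | intermediate
11 | ring-D C6 arylzinc chloride, 3-OH as chloromagnesium alkoxide | C(c1ccccc1)Oc1c([Zn]Cl)c(OCc2ccccc2)c2c(c1Br)O[C@H](c1cc(OCc3ccccc3)c(OCc3ccccc3)c(OCc3ccccc3)c1)[C@H](O[Mg]Cl)C2 | intermediate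
12 | (2R,3R)-5,7-bis(benzyloxy)-6-{(2S)-7-(benzyloxy)-2-[3,4,5-tris(benzyloxy)phenyl]-2H-chromen-4-yl}-8-bromo-2-[3,4,5-tris(benzyloxy)phenyl]chroman-3-ol | C(c1ccccc1)Oc1c(C3=C[C@@H](c4cc(OCc5ccccc5)c(OCc5ccccc5)c(OCc5ccccc5)c4)Oc4cc(OCc5ccccc5)ccc34)c(OCc2ccccc2)c2c(c1Br)O[C@H](c1cc(OCc3ccccc3)c(OCc3ccccc3)c(OCc3ccccc3)c1)[C@H](O)C2 | intermediate
13 | C3 alkylborane from 12 (boron at upper C3, H at C4, lower 3-OH as O-borane) | C(c1ccccc1)Oc1ccc2c(c1)O[C@H](c1cc(OCc3ccccc3)c(OCc3ccccc3)c(OCc3ccccc3)c1)[C@@H](B)[C@@H]2c1c(OCc3ccccc3)c(Br)c2c(c1OCc3ccccc3)C[C@@H](OB)[C@@H](c1cc(OCc3ccccc3)c(OCc3ccccc3)c(OCc3ccccc3)c1)O2 | intermediate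
14 | (2R,3R)-5,7-bis(benzyloxy)-6-{(2R,3S,4S)-7-(benzyloxy)-3-hydroxy-2-[3,4,5-tris(benzyloxy)phenyl]chroman-4-yl}-8-bromo-2-[3,4,5-tris(benzyloxy)phenyl]chroman-3-ol | C(c1ccccc1)Oc1ccc2c(c1)O[C@H](c1cc(OCc3ccccc3)c(OCc3ccccc3)c(OCc3ccccc3)c1)[C@@H](O)[C@@H]2c1c(OCc3ccccc3)c(Br)c2c(c1OCc3ccccc3)C[C@@H](O)[C@@H](c1cc(OCc3ccccc3)c(OCc3ccccc3)c(OCc3ccccc3)c1)O2 | intermediate
15 | robinetinidol-(4α→6)-(−)-epigallocatechin, (2R,3R)-6-[(2R,3S,4S)-3,7-dihydroxy-2-(3,4,5-trihydroxyphenyl)chroman-4-yl]-2-(3,4,5-trihydroxyphenyl)chromane-3,5,7-triol | Oc1ccc2c(c1)O[C@H](c1cc(O)c(O)c(O)c1)[C@@H](O)[C@@H]2c1c(O)cc2c(c1O)C[C@@H](O)[C@@H](c1cc(O)c(O)c(O)c1)O2 | target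

## Step count and least certain steps

Total: 9 steps. Longest linear sequence: 6 steps (1, 2, 3, 7, 8, 9 or 4, 5, 6, 7, 8, 9).

**Step 8 (key step).** The most likely failures are β-elimination of the C3 boron with the ring oxygen O1 during the alkaline oxidation, which would open ring C, and slow addition at the crowded alkene with erosion of facial selectivity. The fallback sets out from 12 and returns at 14. Dihydroxylation of 12 with OsO4 (cat.) and N-methylmorpholine N-oxide, anti to the ring-B aryl, should give the cis-3,4-diol F1. Both secondary hydroxyls are silylated with chlorodiisopropylsilane and imidazole to give the bis(diisopropylsilyl) ether F2. CF3CO2H at −78 °C ionises the tertiary, doubly benzylic C4 hydroxyl, and the Si–H on O3 delivers hydride to the same face, which places H4 cis to O3 and gives the silyl trifluoroacetate F3. Bu4NF then removes both silyl groups to give 14.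

**Step 7.** The most likely failures are incomplete iodine–magnesium exchange on the electron-rich ring and slow reductive elimination between two hindered sp2 carbons, with protodemetalation or insertion into the C8–Br bond taking over. The fallback sets out from 5 and 9 and returns at 12. The polarity is reversed so that no aryl Grignard is needed: Miyaura borylation of 5 (bis(pinacolato)diboron, PdCl2(dppf), KOAc, dioxane) gives the alkenyl pinacol boronate F4, and Suzuki–Miyaura coupling of F4 with iodide 9 (Pd(OAc)2, SPhos, K3PO4, toluene–H2O) gives 12; the free 3-OH is tolerated.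

**Step 3.** The most likely failures are loss of configuration at C2 if the activated ketone opens at the O1–C2 bond, and sulfonylation of the electron-rich ring A. The fallback sets out from 4 and 10 and returns at 12, avoiding any enol derivative. Grignard 10 is added to the carbonyl of 4 in the presence of LaCl3·2LiCl to give the tertiary C4 carbinol F5 as both C4 epimers. Dehydration with pyridinium p-toluenesulfonate in CH2Cl2 at 0 °C in the dark then gives 12.

**Step 2.** The most likely failures are slow carbopalladation of the donor-substituted chromone, with protodeboronation of 3, and insufficient enantioselectivity. The fallback sets out from 2 and 3 and returns at 4, replacing asymmetric induction with resolution. A 1,4-addition without a chiral ligand ([RhCl(cod)]2, KOH, dioxane–H2O) gives the racemic flavanone F6. Transfer hydrogenation with RuCl(p-cymene)[(R,R)-TsDPEN] in HCO2H–Et3N is run as a kinetic resolution, in which the 2R ketone should be reduced to the cis-flavan-4-ol F7 and (2S)-4 is recovered.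

## Further compounds

F1 | step 8 | (2R,3R)-5,7-bis(benzyloxy)-6-{(2R,3R,4R)-7-(benzyloxy)-3,4-dihydroxy-2-[3,4,5-tris(benzyloxy)phenyl]chroman-4-yl}-8-bromo-2-[3,4,5-tris(benzyloxy)phenyl]chroman-3-ol | C(c1ccccc1)Oc1ccc2c(c1)O[C@H](c1cc(OCc3ccccc3)c(OCc3ccccc3)c(OCc3ccccc3)c1)[C@@H](O)[C@]2(O)c1c(OCc3ccccc3)c(Br)c2c(c1OCc3ccccc3)C[C@@H](O)[C@@H](c1cc(OCc3ccccc3)c(OCc3ccccc3)c(OCc3ccccc3)c1)O2
F2 | step 8 | bis(O-diisopropylsilyl) ether of F1 at the upper and lower 3-hydroxyls, 4-OH free | C(c1ccccc1)Oc1ccc2c(c1)O[C@H](c1cc(OCc3ccccc3)c(OCc3ccccc3)c(OCc3ccccc3)c1)[C@@H](O[SiH](C(C)C)C(C)C)[C@]2(O)c1c(OCc3ccccc3)c(Br)c2c(c1OCc3ccccc3)C[C@@H](O[SiH](C(C)C)C(C)C)[C@@H](c1cc(OCc3ccccc3)c(OCc3ccccc3)c(OCc3ccccc3)c1)O2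
F3 | step 8 | 14 carrying a diisopropyl(trifluoroacetoxy)silyl group on the upper O3 and a diisopropylsilyl group on the lower O3 | C(c1ccccc1)Oc1ccc2c(c1)O[C@H](c1cc(OCc3ccccc3)c(OCc3ccccc3)c(OCc3ccccc3)c1)[C@@H](O[Si](C(C)C)(C(C)C)OC(=O)C(F)(F)F)[C@@H]2c1c(OCc3ccccc3)c(Br)c2c(c1OCc3ccccc3)C[C@@H](O[SiH](C(C)C)C(C)C)[C@@H](c1cc(OCc3ccccc3)c(OCc3ccccc3)c(OCc3ccccc3)c1)O2
F4 | step 7 | 2-{(2S)-7-(benzyloxy)-2-[3,4,5-tris(benzyloxy)phenyl]-2H-chromen-4-yl}-4,4,5,5-tetramethyl-1,3,2-dioxaborolane | CC1(C)OB(OC1(C)C)C1=C[C@@H](c2cc(OCc3ccccc3)c(OCc3ccccc3)c(OCc3ccccc3)c2)Oc2cc(OCc3ccccc3)ccc12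
F5 | step 3 | (2R,3R)-5,7-bis(benzyloxy)-6-{(2S,4RS)-7-(benzyloxy)-4-hydroxy-2-[3,4,5-tris(benzyloxy)phenyl]chroman-4-yl}-8-bromo-2-[3,4,5-tris(benzyloxy)phenyl]chroman-3-ol | C(c1ccccc1)Oc1c(C3(O)C[C@@H](c4cc(OCc5ccccc5)c(OCc5ccccc5)c(OCc5ccccc5)c4)Oc4cc(OCc5ccccc5)ccc34)c(OCc2ccccc2)c2c(c1Br)O[C@H](c1cc(OCc3ccccc3)c(OCc3ccccc3)c(OCc3ccccc3)c1)[C@H](O)C2
F6 | step 2 | (2RS)-7-(benzyloxy)-2-[3,4,5-tris(benzyloxy)phenyl]-2,3-dihydro-4H-chromen-4-one | O=C1CC(c2cc(OCc3ccccc3)c(OCc3ccccc3)c(OCc3ccccc3)c2)Oc2cc(OCc3ccccc3)ccc12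
F7 | step 2 | (2R,4R)-7-(benzyloxy)-2-[3,4,5-tris(benzyloxy)phenyl]chroman-4-ol | O[C@@H]1C[C@H](c2cc(OCc3ccccc3)c(OCc3ccccc3)c(OCc3ccccc3)c2)Oc2cc(OCc3ccccc3)ccc12
A1 | alternative 1 | (2R,3S,4R)-7-(benzyloxy)-2-[3,4,5-tris(benzyloxy)phenyl]chromane-3,4-diol | C(c1ccccc1)Oc1ccc2c(c1)O[C@H](c1cc(OCc3ccccc3)c(OCc3ccccc3)c(OCc3ccccc3)c1)[C@@H](O)[C@@H]2O
A2 | alternative 2 | (E)-1-[4-(benzyloxy)-2-hydroxyphenyl]-3-[3,4,5-tris(benzyloxy)phenyl]prop-2-en-1-one | O=C(/C=C/c1cc(OCc2ccccc2)c(OCc2ccccc2)c(OCc2ccccc2)c1)c1ccc(OCc2ccccc2)cc1O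
A3 | alternative 2 | (E)-1-[4-(benzyloxy)-2-hydroxyphenyl]-1-{(2R,3R)-5,7-bis(benzyloxy)-8-bromo-3-hydroxy-2-[3,4,5-tris(benzyloxy)phenyl]chroman-6-yl}-3-[3,4,5-tris(benzyloxy)phenyl]prop-2-en-1-ol, both carbinol epimers | OC(/C=C/c1cc(OCc2ccccc2)c(OCc2ccccc2)c(OCc2ccccc2)c1)(c1ccc(OCc2ccccc2)cc1O)c1c(OCc2ccccc2)c(Br)c2c(c1OCc3ccccc3)C[C@@H](O)[C@@H](c1cc(OCc3ccccc3)c(OCc3ccccc3)c(OCc3ccccc3)c1)O2
A4 | alternative 3 | (2R,3S,4S)-7-(benzyloxy)-4-(2,4,6-trihydroxyphenyl)-2-[3,4,5-tris(benzyloxy)phenyl]chroman-3-ol | C(c1ccccc1)Oc1ccc2c(c1)O[C@H](c1cc(OCc3ccccc3)c(OCc3ccccc3)c(OCc3ccccc3)c1)[C@@H](O)[C@@H]2c1c(O)cc(O)cc1O
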